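Everything rests on building pyran ring D last, by disconnecting the C5'–vinyl carbon bond and the O4'–C(CH3)2 bond of the dimethylchromene. The key step exploits ring B: the free 4'-OH steers 3-methylbut-2-enal to C5'–H, the open ortho carbon para to the 2'-OMe group, so one operation adds all five carbons and closes ring D. Its precursor is a single-enantiomer cis-(3S,4S)-isoflavan-4-ol, obtained by ketone α-arylation and transfer hydrogenation with dynamic kinetic resolution; C4 is a silylated carbinol, so C3 cannot enolise. O4 (TES) and O7 (TIPS) are differentiated, so the later oxidation meets no free phenol and only a weakly acidic desilylation follows it.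

Key step: step 7

Remark on the chemistry: isoflavonoid numbering is used (rings A and C = the chroman, ring B = the C3 aryl ring with primed atoms, ring D = the pyran). The stereocentre of the target reads as 3S. The C3–H of an isoflavanone (benzylic and α to the ketone) is assumed to racemise under base, so no basic reagent is used once the C4 ketone is back in place (steps 9 and 10).

Step 1
Reactants: 1 7-hydroxychroman-4-one
Product: 2 7-(triisopropylsilyloxy)chroman-4-one
Conditions: TIPSCl, imidazole, DMF, rt
Reagents that add atoms: triisopropylsilyl chloride (TIPSCl), CC(C)[Si](Cl)(C(C)C)C(C)C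
Why: Imidazole-promoted O-silylation of the only hydroxyl group; the bulky TIPS ether is chosen because it should outlast the hot phosphate base of step 3 and all acidic steps, yet leave easily at the end when it again sits para to the ketone.

Step 2
Reactants: 3 4-bromo-3-methoxyphenol
Product: 4 4-(benzyloxy)-1-bromo-2-methoxybenzene
Conditions: BnBr, K2CO3, acetone, reflux
Reagents that add atoms: benzyl bromide (BnBr), BrCc1ccccc1
Why: Williamson ether synthesis at the single acidic site; benzyl tolerates base, palladium coupling and formate reduction and can be removed by hydrogenolysis while the molecule still has no alkene.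

Step 3
Reactants: 2 7-(triisopropylsilyloxy)chroman-4-one; 4 4-(benzyloxy)-1-bromo-2-methoxybenzene
Product: 5 rac-3-[4-(benzyloxy)-2-methoxyphenyl]-7-(triisopropylsilyloxy)chroman-4-one
Conditions: Pd(OAc)2 (3 mol %), XPhos (6 mol %), K3PO4 (2.5 equiv), toluene, 100 °C, 2 in slight excess
Reagents that add atoms: none
Why: Palladium-catalysed ketone α-arylation (Buchwald–Hartwig type), known for chroman-4-ones: C3 is the only enolisable carbon, the mild insoluble base limits retro-oxa-Michael opening of ring C and attack on silicon, the ortho-methoxy group blocks a second arylation, and C3 is deliberately formed racemic.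

Step 4
Reactants: 5 rac-3-[4-(benzyloxy)-2-methoxyphenyl]-7-(triisopropylsilyloxy)chroman-4-one
Product: 6 cis-(3S,4S)-3-[4-(benzyloxy)-2-methoxyphenyl]-7-(triisopropylsilyloxy)chroman-4-ol
Conditions: RuCl(p-cymene)[(S,S)-TsDPEN] (2 mol %), HCO2H/Et3N (amine in excess), EtOAc, 40 °C
Reagents that add atoms: none
Why: Noyori–Ikariya asymmetric transfer hydrogenation with dynamic kinetic resolution, known for isoflavanones: Et3N racemises C3 through the enol faster than reduction, the (S,S) catalyst sets 4S as it does for chroman-4-one (CH/π contact of p-cymene with ring A), and hydride enters anti to the C3 aryl group, so only the 3S ketone is consumed and the cis-(3S,4S) alcohol should result.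

Step 5
Reactants: 6 cis-(3S,4S)-3-[4-(benzyloxy)-2-methoxyphenyl]-7-(triisopropylsilyloxy)chroman-4-ol
Product: 7 cis-(3S,4S)-3-[4-(benzyloxy)-2-methoxyphenyl]-4-(triethylsilyloxy)-7-(triisopropylsilyloxy)chroman
Conditions: TESCl, imidazole, DMAP (cat.), DMF, rt
Reagents that add atoms: triethylsilyl chloride (TESCl), CC[Si](Cl)(CC)CC
Why: Standard O-silylation under non-ionising conditions; TES masks the electron-rich benzylic carbinol against dehydration in step 7 and, unlike a bulkier silyl group, can later be removed by mild aqueous acid that leaves the aryl TIPS ether alone.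

Step 6
Reactants: 7 cis-(3S,4S)-3-[4-(benzyloxy)-2-methoxyphenyl]-4-(triethylsilyloxy)-7-(triisopropylsilyloxy)chroman
Product: 8 3-methoxy-4-[(3S,4S)-4-(triethylsilyloxy)-7-(triisopropylsilyloxy)chroman-3-yl]phenol (cis)
Conditions: H2 (1 atm), Pd/C (10 wt % Pd), EtOAc, rt
Reagents that add atoms: none
Why: Catalytic hydrogenolysis cleaves the aryl benzyl ether far faster than the hindered C4–O bond, EtOAc instead of an alcohol keeps the TES ether intact over Pd/C, and no alkene is present yet.

Step 7
Reactants: 8 3-methoxy-4-[(3S,4S)-4-(triethylsilyloxy)-7-(triisopropylsilyloxy)chroman-3-yl]phenol; 9 3-methylbut-2-enal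
Product: 12 cis-(3S,4S)-3-(7-methoxy-2,2-dimethyl-2H-chromen-6-yl)-4-(triethylsilyloxy)-7-(triisopropylsilyloxy)chroman, via benzodioxaborin 10 (not isolated), via ortho-quinone methide 11 (not isolated)
Conditions: 9 (3 equiv), PhB(OH)2 (1.2 equiv), EtCO2H (0.3 equiv), toluene, reflux, Dean–Stark
Reagents that add atoms: none
Why: PhB(OH)2 binds the 4'-phenol and, with acid catalysis, delivers the carbonyl carbon of 9 through a cyclic six-membered transition state to the ortho carbon C5' (C5'–C bond), giving benzodioxaborin 10. At reflux 10 expels PhBO in a retro-[4+2] fragmentation to the ortho-quinone methide 11, whose Z isomer closes ring D by a thermal disrotatory oxa-6π electrocyclisation that forms the O4'–C(CH3)2 bond and restores the aromaticity of ring B. The closest known reaction is the phenylboronic acid-mediated chromenylation of phenols with enals, which converts 3-methoxyphenol and 9 into 7-methoxy-2,2-dimethylchromene. No stereocentre is created, because the new sp3 carbon carries two methyl groups, and C3 and C4 are spectators since neither is α to a carbonyl group. The step needs C5' over C3' and ring B over ring A: C5' is para to the 2'-OMe donor and flanked by C6'–H, C3' is wedged between two oxygen substituents, and ring A offers no free phenol for boron to bind because O7 is silylated. Only catalytic carboxylic acid and azeotropic removal of water are used, so the C4 TES ether and the aryl TIPS ether should persist.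

Step 8
Reactants: 12 cis-(3S,4S)-3-(7-methoxy-2,2-dimethyl-2H-chromen-6-yl)-4-(triethylsilyloxy)-7-(triisopropylsilyloxy)chroman
Product: 13 cis-(3S,4S)-3-(7-methoxy-2,2-dimethyl-2H-chromen-6-yl)-7-(triisopropylsilyloxy)chroman-4-ol
Conditions: AcOH/THF/H2O (3:1:1), rt
Reagents that add atoms: none
Why: Mild acid hydrolysis of a silyl ether discriminates by type and size (alkyl TES goes, the very acid-stable aryl TIPS stays), the chromene tolerates dilute acetic acid, and in water any reversible ionisation at C4 only returns a carbinol that is oxidised next anyway.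

Step 9
Reactants: 13 cis-(3S,4S)-3-(7-methoxy-2,2-dimethyl-2H-chromen-6-yl)-7-(triisopropylsilyloxy)chroman-4-ol
Product: 14 (3S)-3-(7-methoxy-2,2-dimethyl-2H-chromen-6-yl)-7-(triisopropylsilyloxy)chroman-4-one
Conditions: DMP (1.3 equiv), CH2Cl2, 0 °C to rt; aq. Na2S2O3/pH 7 phosphate work-up
Reagents that add atoms: none
Why: Dess–Martin oxidation runs base-free in a weakly acidic medium, a type of oxidation that turns isoflavan-4-ols into isoflavanones with C3 retained, and with O7 still silylated there is no phenol or para-hydroxybenzyl alcohol for the oxidant to attack.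

Step 10
Reactants: 14 (3S)-3-(7-methoxy-2,2-dimethyl-2H-chromen-6-yl)-7-(triisopropylsilyloxy)chroman-4-one
Product: 15 (3S)-7-hydroxy-3-(7-methoxy-2,2-dimethyl-2H-chromen-6-yl)chroman-4-one (target)
Conditions: Et3N·3HF (3 equiv), THF, 0 °C to rt; pH 7 phosphate work-up
Reagents that add atoms: none
Why: Fluoride desilylation of an aryl silyl ether that lies para to the C4 ketone (a vinylogous silyl ester, hence very labile) should proceed in this weakly acidic reagent, which holds no base able to enolise C3 and is too mild to open or hydrate the chromene.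

Compound list
1 | 7-hydroxychroman-4-one | O=C1CCOc2cc(O)ccc12 | starting material
2 | 7-(triisopropylsilyloxy)chroman-4-one | O=C1CCOc2cc(O[Si](C(C)C)(C(C)C)C(C)C)ccc12 | intermediate
3 | 4-bromo-3-methoxyphenol | COc1cc(O)ccc1Br | starting material
4 | 4-(benzyloxy)-1-bromo-2-methoxybenzene | COc1cc(OCc2ccccc2)ccc1Br | intermediate
5 | rac-3-[4-(benzyloxy)-2-methoxyphenyl]-7-(triisopropylsilyloxy)chroman-4-one | COc1cc(OCc2ccccc2)ccc1C1COc2cc(O[Si](C(C)C)(C(C)C)C(C)C)ccc2C1=O | intermediate
6 | cis-(3S,4S)-3-[4-(benzyloxy)-2-methoxyphenyl]-7-(triisopropylsilyloxy)chroman-4-ol | COc1cc(OCc2ccccc2)ccc1[C@H]1COc2cc(O[Si](C(C)C)(C(C)C)C(C)C)ccc2[C@H]1O | intermediate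
7 | cis-(3S,4S)-3-[4-(benzyloxy)-2-methoxyphenyl]-4-(triethylsilyloxy)-7-(triisopropylsilyloxy)chroman | COc1cc(OCc2ccccc2)ccc1[C@H]1COc2cc(O[Si](C(C)C)(C(C)C)C(C)C)ccc2[C@H]1O[Si](CC)(CC)CC | intermediate
8 | 3-methoxy-4-[(3S,4S)-4-(triethylsilyloxy)-7-(triisopropylsilyloxy)chroman-3-yl]phenol (cis; precursor of the key step) | COc1cc(O)ccc1[C@H]1COc2cc(O[Si](C(C)C)(C(C)C)C(C)C)ccc2[C@H]1O[Si](CC)(CC)CC | intermediate
9 | 3-methylbut-2-enal | CC(C)=CC=O | starting material
10 | 4-(2-methylprop-1-enyl)-2-phenyl-4H-1,3,2-benzodioxaborin fused at C4'–C5' of ring B, both epimers at the new boronate carbon, (3S,4S) chroman unchanged | COc1cc2OB(c3ccccc3)OC(C=C(C)C)c2cc1[C@H]1COc2cc(O[Si](C(C)C)(C(C)C)C(C)C)ccc2[C@H]1O[Si](CC)(CC)CC | intermediate (not isolated)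
11 | ortho-quinone methide of ring B (C4'=O, C5'=CH–CH=C(CH3)2, drawn as the Z isomer that can cyclise), (3S,4S) chroman unchanged | CC(C)=C/C=C1/C=C([C@H]2COc3cc(O[Si](C(C)C)(C(C)C)C(C)C)ccc3[C@H]2O[Si](CC)(CC)CC)C(OC)=CC1=O | intermediate (not isolated)
12 | cis-(3S,4S)-3-(7-methoxy-2,2-dimethyl-2H-chromen-6-yl)-4-(triethylsilyloxy)-7-(triisopropylsilyloxy)chroman (product of the key step) | COc1cc2OC(C)(C)C=Cc2cc1[C@H]1COc2cc(O[Si](C(C)C)(C(C)C)C(C)C)ccc2[C@H]1O[Si](CC)(CC)CC | intermediate
13 | cis-(3S,4S)-3-(7-methoxy-2,2-dimethyl-2H-chromen-6-yl)-7-(triisopropylsilyloxy)chroman-4-ol | COc1cc2OC(C)(C)C=Cc2cc1[C@H]1COc2cc(O[Si](C(C)C)(C(C)C)C(C)C)ccc2[C@H]1O | intermediate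
14 | (3S)-3-(7-methoxy-2,2-dimethyl-2H-chromen-6-yl)-7-(triisopropylsilyloxy)chroman-4-one | COc1cc2OC(C)(C)C=Cc2cc1[C@H]1COc2cc(O[Si](C(C)C)(C(C)C)C(C)C)ccc2C1=O | intermediate
15 | (3S)-7-hydroxy-3-(7-methoxy-2,2-dimethyl-2H-chromen-6-yl)chroman-4-one | COc1cc2c(cc1[C@H]1COc3cc(O)ccc3C1=O)C=CC(C)(C)O2 | target

Total step count: 10. Longest linear sequence: 9 steps (step 1 or step 2, then steps 3 to 10).

Steps most likely to fail

Step 7. The ortho C-alkylation of a monohydric phenol may be sluggish. Part of the attack may go to C3'. The long acidic reflux may also strip the TES group and start ionisation at C4. The fallback sets out from 8 and returns at 12, and it makes the O–C bond first in an acid-free medium. Phenol 8 is O-alkylated with 3-chloro-3-methylbut-1-yne (K2CO3, KI, CuI cat., acetone, reflux) to the aryl 1,1-dimethylpropargyl ether F1. Heating in o-xylene at 140 °C then triggers aromatic Claisen rearrangement to C5', a 1,5-hydrogen shift and the same oxa-6π closure, which should give 12.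

Step 3. Ring C may open by retro-oxa-Michael reaction under hot base. Oxidative addition and reductive elimination may be slow with an electron-rich, ortho-substituted bromide. The base may also erode the TIPS ether. The fallback sets out from 4 and returns at 6, and it replaces enolate chemistry by a biaryl-type coupling.
- Miyaura borylation of 4 (B2pin2, PdCl2(dppf), KOAc, dioxane, 80 °C) gives the pinacol boronate F2.
- Commercial 2,4-dihydroxyacetophenone is silylated selectively at the non-chelated 4-OH (TIPSCl, imidazole) to the acetophenone F3.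
- F3 is condensed with DMF dimethyl acetal to the enaminone F4, which is cyclised with I2 in CHCl3 to the 3-iodochromone F5.
- Suzuki–Miyaura coupling of F2 with F5 (PdCl2(dppf), K3PO4, dioxane with a little water, 60 °C) gives the isoflavone F6.
- Under the conditions of step 4, F6 should undergo conjugate reduction to 5 in the flask, followed by the same dynamic kinetic resolution, to give 6.

Step 10. Configuration at C3 may erode by enolisation during or after the desilylation, since this step handles the finished, configurationally labile ketone. The fallback sets out from 12 and returns at 15, and it makes the oxidation the very last operation. TBAF in THF removes both silyl groups while C4 is still a carbinol, giving the chroman-4,7-diol F7. DDQ (1 equiv, dioxane, rt) then oxidises the para-hydroxybenzylic carbinol by hydride abstraction from C4–H, a known reaction of para-hydroxybenzyl alcohols, directly to 15. This path also bypasses steps 8 and 9.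

Further compounds
F1 | step 7 | cis-(3S,4S)-3-[2-methoxy-4-(2-methylbut-3-yn-2-yloxy)phenyl]-4-(triethylsilyloxy)-7-(triisopropylsilyloxy)chroman | COc1cc(OC(C)(C)C#C)ccc1[C@H]1COc2cc(O[Si](C(C)C)(C(C)C)C(C)C)ccc2[C@H]1O[Si](CC)(CC)CC
F2 | step 3 | 2-[4-(benzyloxy)-2-methoxyphenyl]-4,4,5,5-tetramethyl-1,3,2-dioxaborolane | COc1cc(OCc2ccccc2)ccc1B1OC(C)(C)C(C)(C)O1
F3 | step 3 | 1-[2-hydroxy-4-(triisopropylsilyloxy)phenyl]ethanone | CC(=O)c1ccc(O[Si](C(C)C)(C(C)C)C(C)C)cc1O
F4 | step 3 | (E)-3-(dimethylamino)-1-[2-hydroxy-4-(triisopropylsilyloxy)phenyl]prop-2-en-1-one | CN(C)/C=C/C(=O)c1ccc(O[Si](C(C)C)(C(C)C)C(C)C)cc1O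
F5 | step 3 | 3-iodo-7-(triisopropylsilyloxy)-4H-chromen-4-one | O=c1c(I)coc2cc(O[Si](C(C)C)(C(C)C)C(C)C)ccc12
F6 | step 3 | 3-[4-(benzyloxy)-2-methoxyphenyl]-7-(triisopropylsilyloxy)-4H-chromen-4-one | COc1cc(OCc2ccccc2)ccc1-c1coc2cc(O[Si](C(C)C)(C(C)C)C(C)C)ccc2c1=O
F7 | step 10 | cis-(3S,4S)-3-(7-methoxy-2,2-dimethyl-2H-chromen-6-yl)chroman-4,7-diol | COc1cc2OC(C)(C)C=Cc2cc1[C@H]1COc2cc(O)ccc2[C@H]1O
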